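The data come from a simulation with constants of no real substance, and the scatter is random.

I decide to carry a share of the partner, not an equilibrium constant.

in all of them: starting material 0.050 M
- Friday's: second substrate 0.10 M; partner 0.075 M; free catalyst 0.12 mM; temperature 89 °C; run made earlier
- Thursday's: second substrate 0.10 M; partner 0.075 M; free catalyst 0.50 mM; temperature 97 °C; run made earlier
- Saturday's: second substrate 0.10 M; partner 0.037 M; free catalyst 0.25 mM; temperature 89 °C; run made earlier
- zeta: second substrate 0.100 M; partner 0.0750 M; free catalyst 0.25 mM; temperature 100 °C; time 12 d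
- eta: second substrate 0.100 M; partner 0.0750 M; free catalyst 0.25 mM; at 100 °C until 2.5 d, from then on at 85 °C; time 12 d
- gamma: second substrate 0.100 M; partner 0.0750 M; free catalyst 0.25 mM; temperature 85 °C; time 12 d

| run | time / d | target / % | starting material / % |
|---|---|---|---|
| Friday's | 6.00 | 33.9 | 65.7 |
| Friday's | 15.0 | 43.3 | 56.9 |
| Friday's | 25.0 | 43.4 | 56.4 |
| Thursday's | 1.25 | 39.5 | 60.3 |
| Thursday's | 2.50 | 41.2 | 58.2 |
| Thursday's | 6.00 | 40.6 | 57.8 |
| Thursday's | 15.0 | 41.6 | 57.7 |
| Saturday's | 3.00 | 14.6 | 85.8 |
| Saturday's | 8.00 | 16.3 | 83.4 |
| Saturday's | 15.0 | 16.0 | 83.1 |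
| Saturday's | 25.0 | 15.8 | 83.7 |

(standard deviation of a reading: 0.5 percentage points)



* the flask that comes out highest in amount of target, in percent of the starting material charged, or "all alike" when all lie within 1.5 percentage points (zeta / eta / gamma / all alike)
* target at the end, in percent of the starting material charged, zeta
* target at the end, in percent of the starting material charged, eta
* target at the end, in percent of the starting material charged, gamma

Q: Why do the readings stop with starting material left?

A: My reading is that the stop follows the partner, the limiting reagent. With [partner] = 0.037 M instead of 0.075 M, Saturday's run stands at 15.8 %, Friday's at 43.4 %. Target formed per partner charged is 0.214 in Saturday's run and 0.289 in Friday's. So, if the partner is consumed, the rest of it goes somewhere unseen.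

Q: What do you carry?

A: The mean of Friday's and Thursday's last readings gives 0.283, the partner share, target formed per partner charged. Multiplied by [partner]/[starting material], it gives 42.5 % for each new flask.

Q: Is a mean fair? The share isn't constant.

A: It isn't. Read across Saturday's and Friday's runs, the extra partner gave 0.363, though their catalyst differs too. So the mean serves one charge of starting material, second substrate and partner, and the new flasks have that charge. Their free catalyst lies above Friday's and below Thursday's.

Q: And temperature?

A: Thursday's run is hotter and richer in catalyst, two changes at once, so its gap of 1.8 percentage points from Friday's can't be divided between them. The mean lies 0.9 points from either reading. But flasks are judged against each other, and the gap is larger than the margin of 1.5 points. It exceeds it by 0.3 points, less than the 0.5 points of one reading. So I say all alike, thinly.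

Q: Does gamma finish?

A: Probably. Catalyst times time in gamma is 1.67 times that of Friday's run at its 15.0 d reading, though gamma runs at 85 °C against 89 °C.

The forecast differs from my reckoning. It says “these look like equilibria, not stalled reactions”, gives 40.4 % for zeta, 44.2 % for eta and 43.7 % for gamma, and names eta.

The flasks give 41.8 % for zeta, 41.9 % for eta and 42.5 % for gamma, so the answer is all alike, with a spread of 0.70 points.

    second substrate + free catalyst ⇌ catalyst intermediate B (K = 6.80 L mol⁻¹, k = 0.0610 L mol⁻¹ s⁻¹, Ea = 72.0 kJ mol⁻¹, ΔH = 12.0 kJ mol⁻¹)
    starting material + free catalyst ⇌ catalyst intermediate A (K = 58.0 L mol⁻¹, k = 0.170 L mol⁻¹ s⁻¹, Ea = 73.0 kJ mol⁻¹, ΔH = −12.0 kJ mol⁻¹)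
    second substrate ⇌ dormant form (K = 0.140, k = 6.00 × 10⁻⁶ s⁻¹, Ea = 120 kJ mol⁻¹, ΔH = −26.0 kJ mol⁻¹)
    partner + catalyst intermediate B → free catalyst + second product (k = 1.10 L mol⁻¹ s⁻¹, Ea = 71.0 kJ mol⁻¹)
    partner + catalyst intermediate A → free catalyst + target (k = 0.0220 L mol⁻¹ s⁻¹, Ea = 86.0 kJ mol⁻¹)
    (constants at 100 °C)

At 12.0 d, zeta holds 0 % of its partner and 0.0541 M of second product. Its partner share is 0.279. The neighbour charged with 0.030 M of starting material also ends with 0 % of its partner and gives 47.6 % of target, so its partner share is 0.190.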